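The benzene ring is not functionalised but built. Its hydroquinone pattern, C1–O(tigloyl) para to C4–OMe with the methyl on C5 beside C4 and the quaternary oxirane carbon on C2 beside C1, is cut into three pieces: an isopropenyl(methoxy)carbene chromium complex (C4, C5, C6), one of its CO ligands (C1 and its oxygen) and a terminal alkyne (C2, C3) that already carries the finished (R)-oxirane and the isobutyrate. One Dötz benzannulation forms C3–C4, C1–C2 and C1–C6, closes the ring and delivers the two oxygens differentiated as OMe and OH; the OH is tigloylated in the same flask. The stereocentre comes from a Sharpless epoxidation of a small enynol.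

Key step: step 5

Remarks on the chemistry
- Arene numbering follows the name of 15: C1 bears O-tigloyl, C2 the oxirane, C4 OMe, C5 CH3.
- The oxirane carbon keeps one spatial arrangement from 9 to 15. It is (S) in the free alcohol 9 and (R) in every ester, only because acylation raises the CIP rank of the CH2O arm above that of the ring CH2.
- In the SMILES of chromium compounds the CO ligands are written as separate fragments.
- Assumption: tiglic anhydride is purchased; otherwise it is made beforehand from tiglic acid and DCC.

Step 1
Reactants: 1 2-bromopropene; 2 chromium hexacarbonyl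
Product: 5 pentacarbonyl[methoxy(prop-1-en-2-yl)carbene]chromium(0), via isopropenyllithium 3 (not isolated), via lithium acylchromate 4 (not isolated)
Conditions: t-BuLi (2.0 equiv), Et2O, −78 °C; Cr(CO)6, Et2O, −78 °C → rt; evaporate; Me3OBF4, CH2Cl2, 0 °C → rt; Ar throughout
Reagents that add atoms: trimethyloxonium tetrafluoroborate, C[O+](C)C.F[B-](F)(F)F
Why: Fischer carbene synthesis, in which bromine–lithium exchange gives the vinyllithium, this adds to a CO ligand of Cr(CO)6 to give the acyl chromate, and O-methylation of the acylate oxygen by the oxonium salt gives the methoxycarbene complex, a type of complex routinely made this way.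

Step 2
Reactants: 6 2-bromoprop-2-en-1-ol; 7 ethynyltrimethylsilane
Product: 8 2-methylidene-4-(trimethylsilyl)but-3-yn-1-ol
Conditions: PdCl2(PPh3)2 (2 mol %), CuI (4 mol %), Et3N, THF, rt
Reagents that add atoms: none
Why: Sonogashira coupling of a 1,1-disubstituted vinyl bromide with a terminal alkyne, which tolerates the free primary alcohol, while the silyl cap prevents a second coupling and oxidative dimerisation at the alkyne terminus.

Step 3
Reactants: 8 2-methylidene-4-(trimethylsilyl)but-3-yn-1-ol
Product: 10 [(2R)-2-[(trimethylsilyl)ethynyl]oxiran-2-yl]methyl 2-methylpropanoate, via epoxy alcohol 9 (not isolated)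
Conditions: Ti(OiPr)4 (10 mol %), L-(+)-DIPT (14 mol %), TBHP (2 equiv, in decane), 4 Å MS, CH2Cl2, −20 °C; P(OMe)3, −20 °C; then i-PrCOCl, Et3N, −20 → 0 °C
Reagents that add atoms: tert-butyl hydroperoxide, CC(C)(C)OO; isobutyryl chloride (2-methylpropanoyl chloride), CC(C)C(Cl)=O
Why: Sharpless asymmetric epoxidation of a 2-substituted allylic alcohol with acylation in the same flask, in which the titanium tartrate delivers the peroxide oxygen to one face of the bound allylic alkoxide; L-(+)-DIPT is the tartrate that turns 2-methylprop-2-en-1-ol into (S)-2-methylglycidol, and because the alkynyl group stands where that methyl stands and is likewise the lowest-ranked substituent, the alcohol should be (S)-9, which is acylated after reduction of the excess peroxide so that the small, acid-sensitive 2,2-disubstituted epoxy alcohol is never isolated and appears as (R)-10 with the arrangement at carbon unchanged.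

Step 4
Reactants: 10 [(2R)-2-[(trimethylsilyl)ethynyl]oxiran-2-yl]methyl 2-methylpropanoate
Product: 11 [(2R)-2-ethynyloxiran-2-yl]methyl 2-methylpropanoate
Conditions: TBAF (1.1 equiv), AcOH (1.2 equiv), THF, 0 °C; concentrate cold, product is volatile
Reagents that add atoms: none
Why: Fluoride-induced protodesilylation of an alkynylsilane, in which the acetic acid buffer protonates the acetylide as it forms and keeps the medium from turning basic, so that the isobutyrate and the oxirane (quaternary carbon, not epimerisable) are left untouched.

Step 5
Reactants: 5 pentacarbonyl[methoxy(prop-1-en-2-yl)carbene]chromium(0); 11 [(2R)-2-ethynyloxiran-2-yl]methyl 2-methylpropanoate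
Product: 15 4-methoxy-5-methyl-2-[(2R)-2-[(2-methylpropanoyloxy)methyl]oxiran-2-yl]phenyl (2E)-2-methylbut-2-enoate, via phenol chromium tricarbonyl complex 12 (not isolated), via free phenol 13 (not isolated), via tiglate chromium tricarbonyl complex 14 (not isolated)
Conditions: 5 (1.0 equiv), 11 (1.2 equiv), degassed THF (0.1 M), 50 °C, Ar; then tiglic anhydride, Et3N, DMAP (cat.), 0 °C → rt; then air, light, rt
Reagents that add atoms: tiglic anhydride [(2E)-2-methylbut-2-enoic anhydride], C/C=C(\C)C(=O)OC(=O)/C(C)=C/C
Why: Thermal loss of one CO from 5 lets the alkyne bind and insert into the Cr=C bond to give an η3-vinylcarbene, CO insertion turns this into a chromium-bound dienylketene, and 6π-electrocyclisation followed by enolisation gives the 4-methoxyphenol as its Cr(CO)3 complex 12, partly free as 13; this is the Dötz benzannulation of an alkenyl(alkoxy)carbene complex with a terminal alkyne. The benzene ring closes in the electrocyclic step, a thermal disrotatory 6π closure that makes the C1–C6 bond after the two insertions have made C3–C4 and C1–C2. No stereocentre is formed: no bond to the quaternary oxirane carbon is made or broken, it cannot epimerise under these neutral conditions, and the two arene-face diastereomers of 12 and 14 converge once chromium is removed. The step needs regiocontrol in the alkyne insertion, and the size difference between the alkyne hydrogen and the fully substituted oxiranyl carbon secures it by placing the substituted carbon away from the carbene carbon and therefore next to the CO-derived C1–OH; phenol formation instead of cyclopentannulation is favoured by chromium, an alkenyl carbene and THF. The single phenolic OH is then acylated by tiglic anhydride under DMAP catalysis before any contact with air, silica or concentration, because an ortho-hydroxyaryl oxirane can open intramolecularly and 4-alkoxyphenols oxidise easily, and air with light finally strips Cr(CO)3 from 14; the carbene is the limiting reagent so that none is left to add to the phenoxide.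

Compound list
1 | 2-bromopropene | C=C(C)Br | starting material
2 | chromium hexacarbonyl | [Cr].[C-]#[O+].[C-]#[O+].[C-]#[O+].[C-]#[O+].[C-]#[O+].[C-]#[O+] | starting material
3 | isopropenyllithium (prop-1-en-2-yllithium) | [Li]C(C)=C | intermediate
4 | lithium pentacarbonyl(2-methyl-1-oxidoprop-2-en-1-ylidene)chromate | C=C(C)C([O-])=[Cr].[Li+].[C-]#[O+].[C-]#[O+].[C-]#[O+].[C-]#[O+].[C-]#[O+] | intermediate
5 | pentacarbonyl[methoxy(prop-1-en-2-yl)carbene]chromium(0) | C=C(C)C(OC)=[Cr].[C-]#[O+].[C-]#[O+].[C-]#[O+].[C-]#[O+].[C-]#[O+] | intermediate
6 | 2-bromoprop-2-en-1-ol | C=C(Br)CO | starting material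
7 | ethynyltrimethylsilane | C[Si](C)(C)C#C | starting material
8 | 2-methylidene-4-(trimethylsilyl)but-3-yn-1-ol | C=C(CO)C#C[Si](C)(C)C | intermediate
9 | [(2S)-2-[(trimethylsilyl)ethynyl]oxiran-2-yl]methanol | C[Si](C)(C)C#C[C@]1(CO)CO1 | intermediate
10 | [(2R)-2-[(trimethylsilyl)ethynyl]oxiran-2-yl]methyl 2-methylpropanoate | C[Si](C)(C)C#C[C@]1(COC(=O)C(C)C)CO1 | intermediate
11 | [(2R)-2-ethynyloxiran-2-yl]methyl 2-methylpropanoate | C#C[C@]1(COC(=O)C(C)C)CO1 | intermediate
12 | tricarbonylchromium(0) η6-complex of 13 (both arene faces) | Oc1cc(C)c(OC)cc1[C@]1(COC(=O)C(C)C)CO1.[Cr].[C-]#[O+].[C-]#[O+].[C-]#[O+] | intermediate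
13 | [(2R)-2-(2-hydroxy-5-methoxy-4-methylphenyl)oxiran-2-yl]methyl 2-methylpropanoate | Oc1cc(C)c(OC)cc1[C@]1(COC(=O)C(C)C)CO1 | intermediate
14 | tricarbonylchromium(0) η6-complex of 15 (both arene faces) | C/C=C(\C)C(=O)Oc1cc(C)c(OC)cc1[C@]1(COC(=O)C(C)C)CO1.[Cr].[C-]#[O+].[C-]#[O+].[C-]#[O+] | intermediate
15 | 4-methoxy-5-methyl-2-[(2R)-2-[(2-methylpropanoyloxy)methyl]oxiran-2-yl]phenyl (2E)-2-methylbut-2-enoate (CNP0256150.1) | C/C=C(\C)C(=O)Oc1cc(C)c(OC)cc1[C@]1(COC(=O)C(C)C)CO1 | target

Total step count: 5. Longest linear sequence: 4 steps (6 → 8 → 10 → 11 → 15; the carbene 5 is made in one step alongside).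

Steps most likely to fail

1. Step 5. The strained propargylic oxirane may not pass unchanged through the chromium vinylcarbene and vinylketene stages (metal-assisted ring opening or rearrangement). The fully substituted neighbour may also retard the electrocyclisation, so that cyclobutenone, furan or cyclopentannulation pathways take over, and the ortho-hydroxyaryl oxirane may open intramolecularly before it is acylated. The fallback keeps the ring construction but installs the oxirane afterwards. It sets out from 8: acylation with isobutyryl chloride, Et3N and DMAP should give 2-methylidene-4-(trimethylsilyl)but-3-yn-1-yl 2-methylpropanoate F1, and buffered TBAF the terminal enyne 2-methylidenebut-3-yn-1-yl 2-methylpropanoate F2. Benzannulation of F2 with 5 (THF, 50 °C) should give, through its chromium tricarbonyl complex F3, the robust phenol 2-(2-hydroxy-5-methoxy-4-methylphenyl)prop-2-en-1-yl 2-methylpropanoate F4, which tolerates release in air and isolation. Tigloylation with tiglic anhydride, Et3N and DMAP should give 4-methoxy-5-methyl-2-[3-(2-methylpropanoyloxy)prop-1-en-2-yl]phenyl (2E)-2-methylbut-2-enoate F5. A Shi epoxidation (oxazolidinone-fused chiral ketone, Oxone, bicarbonate buffer near pH 8, MeCN/H2O, 0 °C) should then epoxidise the electron-rich 1,1-disubstituted aryl alkene and leave the electron-poor tiglate alkene. The catalyst enantiomer is chosen by trial, and the enantiomeric purity is completed by preparative chiral HPLC, since this alkene class does not promise high selectivity. The fallback comes back to the route at 15.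

2. Step 3. Oxygen transfer to the electron-poor, alkyne-conjugated alkene may be slow, the titanium species may open the 2,2-disubstituted oxirane during the long reaction, and facial selectivity may be eroded. The fallback replaces catalyst control by an enzymatic resolution and sets out from 8: hydroxyl-directed epoxidation with VO(acac)2 and TBHP should give racemic [2-[(trimethylsilyl)ethynyl]oxiran-2-yl]methanol F6. Lipase-catalysed kinetic resolution of this primary alcohol by acylation with vinyl 2-methylpropanoate in MTBE, with a lipase selected in a screen for fast acylation of the (S)-alcohol and stopped before half conversion, should deliver the (R)-ester directly. The fallback comes back to the route at 10.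

3. Step 4. Residual basicity of fluoride or of the acetylide may cleave the isobutyrate or open the oxirane, and the small product may be lost on evaporation. The fallback removes silicon before the sensitive groups exist and sets out from 8: K2CO3 in MeOH at 0 °C should give 2-methylidenebut-3-yn-1-ol F7, which is kept as a CH2Cl2 solution and not concentrated to dryness. The asymmetric epoxidation of step 3 with acylation in the same flask should then proceed through [(2S)-2-ethynyloxiran-2-yl]methanol F8 to the terminal alkyne ester. The fallback comes back to the route at 11.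

Further compounds
F1 | step 5 | 2-methylidene-4-(trimethylsilyl)but-3-yn-1-yl 2-methylpropanoate | C=C(COC(=O)C(C)C)C#C[Si](C)(C)C
F2 | step 5 | 2-methylidenebut-3-yn-1-yl 2-methylpropanoate | C=C(COC(=O)C(C)C)C#C
F3 | step 5 | tricarbonylchromium(0) η6-complex of F4 | C=C(COC(=O)C(C)C)c1cc(OC)c(C)cc1O.[Cr].[C-]#[O+].[C-]#[O+].[C-]#[O+]
F4 | step 5 | 2-(2-hydroxy-5-methoxy-4-methylphenyl)prop-2-en-1-yl 2-methylpropanoate | C=C(COC(=O)C(C)C)c1cc(OC)c(C)cc1O
F5 | step 5 | 4-methoxy-5-methyl-2-[3-(2-methylpropanoyloxy)prop-1-en-2-yl]phenyl (2E)-2-methylbut-2-enoate | C/C=C(\C)C(=O)Oc1cc(C)c(OC)cc1C(=C)COC(=O)C(C)C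
F6 | step 3 | racemic [2-[(trimethylsilyl)ethynyl]oxiran-2-yl]methanol | C[Si](C)(C)C#CC1(CO)CO1
F7 | step 4 | 2-methylidenebut-3-yn-1-ol | C=C(CO)C#C
F8 | step 4 | [(2S)-2-ethynyloxiran-2-yl]methanol | C#C[C@]1(CO)CO1
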